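The target left at 2.50 h reads 0% in blue and 0% in ochre, so the target is an intermediate with a peak to be timed.

| flask | solid substrate | partner | protic impurity | remark | time |
|---|---|---|---|---|---|
| blue | 38 mM | 1 equiv | 5.4 mM | run made earlier |  |
| ochre | 59 mM | 1 equiv | 5.4 mM | run made earlier |  |
| flask | 27 mM | 1.00 equiv | 5.40 mM |  | 25 h |

| blue: time / h | blue: target / % | ochre: time / h | ochre: target / % |
|---|---|---|---|
| 0.250 | 18 | 0.250 | 11 |
| 0.833 | 12 | 0.833 | 15 |
| 2.50 | 0 | 2.50 | 0 |
| 8.00 | 0 | 8.00 | 1 |
| 25.0 | 2 | 25.0 | 0 |

(standard deviation of a reading: 2 percentage points)

- when, up to 25 h, the flask holds most target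
- the amount of target, in percent of the solid substrate charged, at that time

- solid substrate is a solid; its amount is given per volume of the solution
- what was read earlier has a scatter of 2 percentage points, one standard deviation
- at the start none of the solid substrate is in solution

At 0.250 h, blue reads 18% of its charge and ochre 11%. Their ratio, 1.64, stands close to the inverse ratio of the charges, 1.55. The supply therefore looks like a constant, zero-order feed at both loadings. My reckoning replaces the early curve by this mean feed, 26.7 mM h⁻¹. Two times then count. One is the time elapsed. The other is the delivery time, the time the mean feed needs to hand over a whole charge. Their ratio is the delivered fraction.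

Blue's delivery time is 1.43 h and ochre's is 2.21 h. At 0.250 h, ochre has 11.3% delivered, and its reading at 0.833 h is still higher. At 0.833 h, blue has 58.3% delivered and its target is lower. So these readings place the peak somewhere between those two delivered fractions.

For this flask the delivery time is 1.01 h, which puts the peak between 0.114 h and 0.592 h, and my reckoning takes the middle, 0.353 h. The feed counts surviving target only, so the delivery time errs long. It gives no height.

The forecast says 0.22 h and 23%, since “the solid runs out sooner”. The flask peaks at 0.382 h with 24.0%.

    solid substrate ⇌ dissolved substrate, rate k1*(cs1 - [dissolved substrate]) while solid is left; crystals form when [dissolved substrate] > cs1 (solubility = 15.0 mM, k = 0.0390 min⁻¹)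
    dissolved substrate + target → side product (k = 140 L mol⁻¹ min⁻¹)
    partner + protic impurity → quenched reagent (k = 3.50 L mol⁻¹ min⁻¹)
    dissolved substrate + partner → target (k = 160 L mol⁻¹ min⁻¹)
    partner ⇌ dormant form (K = 27.0, k = 0.0250 min⁻¹)

At that time this flask has 51.0% of its solid substrate left, so about half is delivered. Its own delivery time is 0.780 h, shorter than 1.01 h. The neighbour with 4.00 equiv of partner has the same solid charge, so it is reckoned with the same delivery time. Its target reaches 63.0%, more than half of the charge. At the same feed, delivering that share takes 0.491 h, later than this flask's peak. At 25.0 h that neighbour holds 63.0% target and 37.0% side product.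

The data are calculated for substances that don't exist; scatter was added.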